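**Plan**

- Numbering: ring A is C1–C6 (C1 the carbonyl carbon between C2 and C6, C4 quaternary), the bridge is C7, ring B is C1'–C6' (C1' on C7, C2' OH, C3' butanoyl, C4' OH, C5' CH3, C6' OCH3). Ring B is a hexasubstituted benzene with oxygen on the alternating carbons C2', C4' and C6' (only O6' methylated), CH3 on C5' and C7 on C1'. This is the sum of a 3-silyloxy vinylketene (C1'–C4', O2', O4') and 1-methoxypropyne (C5', C6').
- Retrosynthesis cuts: prenyl to allyl (metathesis); C2–CO and C3'–CO (the two butanoyl groups); ring A at C5–C6 (Dieckmann-type closure) and C2–C3 (alkyne acylation); ring B at C4'–C5' and C6'–C1'; the cyclobutenone into a silyl ynol ether and ketene.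
- Forward order: four-membered ring (step 4); ring B (step 6) on a cyclobutenone that carries C7, C6, C1 and C2 of ring A as a but-3-ynyl chain; ring A closed onto that chain (steps 8–10); then the second butanoyl group and the prenyl terminus.
- Ring A is closed after ring B because a 4-allyl cyclohexadienone bis(enol ether) is not accessible as one regioisomer and would be open to [3,3] shifts at the temperature of the benzannulation.
- Stereochemistry: the only stereocentre, C4, is set in step 2 by enzymatic desymmetrisation of malonate 3 (acid carbon becomes C3, ester carbon C5); it is quaternary and is not touched again.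

Key step: step 6

Assumption: pig liver esterase is taken to give the (S)-half ester 4, the sense recalled for 2-methylmalonates with short alkyl chains; if 4 is not enantiopure as formed, it is brought to purity by crystallisation of an amine salt before step 8.
Remark: the enolised triones of ring A are drawn as one tautomer.

**Route**

Step 1
Reactants: 1 dimethyl 2-methylpropanedioate; 2 3-bromoprop-1-ene
Product: 3 dimethyl 2-methyl-2-(prop-2-en-1-yl)propanedioate
Conditions: NaH, THF, 0 °C; then 2, rt
Reagents that add atoms: none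
Why: Malonate alkylation: the sodium enolate of 1 is allylated at carbon in an SN2 reaction, and a second alkylation is impossible because 3 has no acidic C–H.

Step 2
Reactants: 3 dimethyl 2-methyl-2-(prop-2-en-1-yl)propanedioate
Product: 4 (2S)-2-(methoxycarbonyl)-2-methylpent-4-enoic acid
Conditions: pig liver esterase, 0.1 M phosphate buffer pH 7.5, 25 °C, pH-stat with 1 M NaOH; then HCl to pH 2
Reagents that add atoms: water, O
Why: Enzymatic desymmetrisation of a prochiral 2,2-disubstituted malonate: the esterase hydrolyses one of the two enantiotopic ester groups and stops at the half ester, so the configuration of C4 is fixed by the enzyme's choice between the two CO2CH3 groups.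

Step 3
Reactants: 5 hexa-1,5-diyne
Product: 8 (hexa-1,5-diyn-1-yloxy)tri(propan-2-yl)silane, via lithium hexa-1,5-diyn-1-ide 6 (not isolated), via lithium hexa-1,5-diyn-1-olate 7 (not isolated)
Conditions: 5 (3 equiv), LiN(SiMe3)2 (2 equiv), t-BuOOH (1 equiv), THF, −78 → 0 °C; then i-Pr3SiOTf, −78 °C
Reagents that add atoms: tert-butyl hydroperoxide, CC(C)(C)OO; triisopropylsilyl trifluoromethanesulfonate, CC(C)[Si](C(C)C)(C(C)C)OS(=O)(=O)C(F)(F)F
Why: Oxidation of a lithium acetylide with lithium tert-butyl peroxide gives the lithium ynolate, which the bulky silyl triflate captures at oxygen (the known acetylide-oxidation route to silyl ynol ethers), and the excess of the symmetrical diyne holds the reaction at one terminus.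

Step 4
Reactants: 8 (hexa-1,5-diyn-1-yloxy)tri(propan-2-yl)silane
Product: 9 2-(but-3-yn-1-yl)-3-{[tri(propan-2-yl)silyl]oxy}cyclobut-2-en-1-one
Conditions: ketene (excess, gas from acetone pyrolysis), CH2Cl2, 0 °C → rt
Reagents that add atoms: ketene, C=C=O
Why: [2+2] cycloaddition of a silyl ynol ether with ketene, the known route to 3-silyloxycyclobutenones: the nucleophilic β-carbon of the ynol ether bonds to the ketene carbonyl carbon, which puts the butynyl chain on C2 and the silyloxy group on C3, and the unactivated terminal alkyne does not react.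

Step 5
Reactants: 10 2-chloro-1,1-dimethoxyethane
Product: 12 1-methoxyprop-1-yne, via sodium methoxyethynide 11 (not isolated)
Conditions: NaNH2 (3 equiv), liq. NH3, −33 °C; then MeI; distil
Reagents that add atoms: iodomethane, CI
Why: Twofold elimination (methanol, then hydrogen chloride) from the chloroacetal with sodium amide gives sodium methoxyethynide, which is methylated at carbon in the same flask, the classical preparation of 1-alkoxyalk-1-ynes.

Step 6
Reactants: 9 2-(but-3-yn-1-yl)-3-{[tri(propan-2-yl)silyl]oxy}cyclobut-2-en-1-one; 12 1-methoxyprop-1-yne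
Product: 17 4-(but-3-yn-1-yl)-3-methoxy-2-methyl-5-{[tri(propan-2-yl)silyl]oxy}phenol, via vinylketene 13 (not isolated), via cyclobutenone adduct 14 (not isolated), via dienylketene 15 (not isolated), via cyclohexadienone tautomer 16 (not isolated)
Conditions: 12 (4 equiv), toluene, sealed tube, 80 → 110 °C
Reagents that add atoms: none
Why: Proposed new method: heating should open 9 by 4π electrocyclic ring opening to the silyloxy vinylketene 13, whose ketene carbonyl carbon bonds to the methyl-bearing carbon of 12 in a [2+2] cycloaddition to give 14, which opens to the dienylketene 15, closes to the cyclohexadienone 16 and tautomerises to the phenol 17. The closest known reaction type is the Danheiser benzannulation of 3-alkyl- and 3-arylcyclobutenones with alkoxy- and silyloxyalkynes to resorcinol monoethers, and thermal opening of 3-alkoxycyclobutenones to vinylketenes is known from squarate-derived 4-hydroxycyclobutenones; untested is the capture of a 3-silyloxy vinylketene by an alkyne between two molecules. Ring B is closed by the 6π electrocyclisation of 15 (C3'–C4' bond) after the cycloaddition has made C4'–C5' and C6'–C1'. No stereocentre is formed. The step needs the regiochemistry of the ketene–alkyne cycloaddition, which the polarisation of the ynol ether secures (its nucleophilic carbon is the one that carries CH3), and chemoselectivity for 12 over the terminal alkyne of the side chain, which is secured by the much higher reactivity of the ynol ether used in excess and by the two-carbon tether, too short for a cycloaddition within the molecule.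

Step 7
Reactants: 17 4-(but-3-yn-1-yl)-3-methoxy-2-methyl-5-{[tri(propan-2-yl)silyl]oxy}phenol
Product: 19 1-{3-(but-3-yn-1-yl)-6-hydroxy-4-methoxy-5-methyl-2-{[tri(propan-2-yl)silyl]oxy}phenyl}butan-1-one, via difluoroboron chelate 18 (not isolated)
Conditions: (PrCO)2O, BF3·OEt2, CH2Cl2, 0 °C → rt; then aq NaOAc, MeOH
Reagents that add atoms: butanoic anhydride, CCCC(=O)OC(=O)CCC
Why: Friedel–Crafts C-acylation with an anhydride and BF3·OEt2, the standard acylation of phloroglucinol ethers: C3' is the only free ring carbon and lies ortho to the free hydroxyl, the ketone is held as a difluoroboron chelate until the acetate work-up, the arene is far more nucleophilic than the terminal alkyne, and the aryl silyl ether is expected to survive at this temperature.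

Step 8
Reactants: 19 1-{3-(but-3-yn-1-yl)-6-hydroxy-4-methoxy-5-methyl-2-{[tri(propan-2-yl)silyl]oxy}phenyl}butan-1-one; 4 (2S)-2-(methoxycarbonyl)-2-methylpent-4-enoic acid
Product: 21 methyl (2S)-7-{3-butanoyl-4-hydroxy-6-methoxy-5-methyl-2-{[tri(propan-2-yl)silyl]oxy}phenyl}-2-methyl-3-oxo-2-(prop-2-en-1-yl)hept-4-ynoate, via acid chloride 20 (not isolated)
Conditions: 4, (COCl)2, cat. DMF, CH2Cl2, 0 °C → rt, evaporate; then 19, PdCl2(PPh3)2 (2 mol %), CuI (4 mol %), Et3N, THF, rt
Reagents that add atoms: none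
Why: Acyl Sonogashira coupling of an acid chloride with a terminal alkyne gives the ynone; the α-quaternary chloride can neither epimerise nor form a ketene, and the C4' hydroxyl, hydrogen-bonded to the ketone and flanked on both sides, is not expected to be acylated by this hindered chloride.

Step 9
Reactants: 21 methyl (2S)-7-{3-butanoyl-4-hydroxy-6-methoxy-5-methyl-2-{[tri(propan-2-yl)silyl]oxy}phenyl}-2-methyl-3-oxo-2-(prop-2-en-1-yl)hept-4-ynoate
Product: 22 methyl (2S,4E)-7-{3-butanoyl-4-hydroxy-6-methoxy-5-methyl-2-{[tri(propan-2-yl)silyl]oxy}phenyl}-5-methoxy-2-methyl-3-oxo-2-(prop-2-en-1-yl)hept-4-enoate (E expected as the major isomer; the geometry is lost in step 10)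
Conditions: MeOH, DABCO (10 mol %), 0 °C → rt
Reagents that add atoms: methanol, CO
Why: Amine-catalysed conjugate addition of methanol to the ynone places the methoxy group on C1 without ambiguity, masks the reactive ynone as a vinylogous ester and leaves C6 as the only position from which ring A can be closed.

Step 10
Reactants: 22 methyl (2S,4E)-7-{3-butanoyl-4-hydroxy-6-methoxy-5-methyl-2-{[tri(propan-2-yl)silyl]oxy}phenyl}-5-methoxy-2-methyl-3-oxo-2-(prop-2-en-1-yl)hept-4-enoate
Product: 24 (4S)-2-({3-butanoyl-4-hydroxy-6-methoxy-5-methyl-2-{[tri(propan-2-yl)silyl]oxy}phenyl}methyl)-3,5-dihydroxy-4-methyl-4-(prop-2-en-1-yl)cyclohexa-2,5-dien-1-one, via ring A methyl enol ether 23 (not isolated)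
Conditions: KN(SiMe3)2 (3.5 equiv), THF, −78 °C → rt; then 1 M HCl, THF, 40 °C
Reagents that add atoms: water, O
Why: Dieckmann-type Claisen condensation: once the phenol and the aryl ketone have taken up base, deprotonation at C6 gives the dienolate of the vinylogous ester, which can reach the methyl ester only through C6 (six-membered ring, whereas attack through C2 would give a four-membered ring), and dilute acid then hydrolyses the unhindered C1 enol ether of 23 to the trione while the aryl silyl ether stays in place and keeps O2' from adding to ring A.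

Step 11
Reactants: 24 (4S)-2-({3-butanoyl-4-hydroxy-6-methoxy-5-methyl-2-{[tri(propan-2-yl)silyl]oxy}phenyl}methyl)-3,5-dihydroxy-4-methyl-4-(prop-2-en-1-yl)cyclohexa-2,5-dien-1-one
Product: 25 (4R)-2-butanoyl-6-({3-butanoyl-4-hydroxy-6-methoxy-5-methyl-2-{[tri(propan-2-yl)silyl]oxy}phenyl}methyl)-3,5-dihydroxy-4-methyl-4-(prop-2-en-1-yl)cyclohexa-2,5-dien-1-one
Conditions: PrCO2H, DCC, DMAP, CH2Cl2, rt
Reagents that add atoms: butanoic acid, CCCC(=O)O
Why: C-acylation of a cyclic 1,3-dione with a carboxylic acid, DCC and DMAP (enol ester formation followed by a DMAP-mediated O-to-C acyl shift), which can only end at C2 because C6 is substituted; the chelated C4' hydroxyl is not acylated and no Lewis acid touches the methylene bridge.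

Step 12
Reactants: 25 (4R)-2-butanoyl-6-({3-butanoyl-4-hydroxy-6-methoxy-5-methyl-2-{[tri(propan-2-yl)silyl]oxy}phenyl}methyl)-3,5-dihydroxy-4-methyl-4-(prop-2-en-1-yl)cyclohexa-2,5-dien-1-one
Product: 26 (4R)-2-butanoyl-6-[(3-butanoyl-2,4-dihydroxy-6-methoxy-5-methylphenyl)methyl]-3,5-dihydroxy-4-methyl-4-(prop-2-en-1-yl)cyclohexa-2,5-dien-1-one
Conditions: Bu4NF, AcOH, THF, 0 °C
Reagents that add atoms: none
Why: Fluoride cleavage of the aryl silyl ether, buffered with acetic acid so that no free phenoxide stands next to the bridge carbon.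

Step 13
Reactants: 26 (4R)-2-butanoyl-6-[(3-butanoyl-2,4-dihydroxy-6-methoxy-5-methylphenyl)methyl]-3,5-dihydroxy-4-methyl-4-(prop-2-en-1-yl)cyclohexa-2,5-dien-1-one
Product: 27 (4R)-2-butanoyl-6-[(3-butanoyl-2,4-dihydroxy-6-methoxy-5-methylphenyl)methyl]-3,5-dihydroxy-4-methyl-4-(3-methylbut-2-en-1-yl)cyclohexa-2,5-dien-1-one
Conditions: 2-methylbut-2-ene (excess), second-generation Grubbs catalyst RuCl2(=CHPh)(PCy3)(1,3-dimesitylimidazolidin-2-ylidene) (5 mol %), CH2Cl2, 40 °C
Reagents that add atoms: 2-methylbut-2-ene, CC=C(C)C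
Why: Olefin cross-metathesis of the monosubstituted allyl group with 2-methylbut-2-ene, the usual late conversion of allyl into prenyl on quaternary carbons of acylphloroglucinols; the enol and aryl double bonds are fully substituted and do not take part, and C4 is not touched.

**Compound list**

1 | dimethyl 2-methylpropanedioate | COC(=O)C(C)C(=O)OC | starting material
2 | 3-bromoprop-1-ene | C=CCBr | starting material
3 | dimethyl 2-methyl-2-(prop-2-en-1-yl)propanedioate | COC(=O)C(C)(CC=C)C(=O)OC | intermediate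
4 | (2S)-2-(methoxycarbonyl)-2-methylpent-4-enoic acid | OC(=O)[C@](C)(CC=C)C(=O)OC | intermediate
5 | hexa-1,5-diyne | C#CCCC#C | starting material
6 | lithium hexa-1,5-diyn-1-ide | [Li+].[C-]#CCCC#C | intermediate
7 | lithium hexa-1,5-diyn-1-olate | [Li+].[O-]C#CCCC#C | intermediate
8 | (hexa-1,5-diyn-1-yloxy)tri(propan-2-yl)silane | C#CCCC#CO[Si](C(C)C)(C(C)C)C(C)C | intermediate
9 | 2-(but-3-yn-1-yl)-3-{[tri(propan-2-yl)silyl]oxy}cyclobut-2-en-1-one | O=C1CC(O[Si](C(C)C)(C(C)C)C(C)C)=C1CCC#C | intermediate
10 | 2-chloro-1,1-dimethoxyethane | COC(CCl)OC | starting material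
11 | sodium methoxyethynide | [Na+].[C-]#COC | intermediate
12 | 1-methoxyprop-1-yne | CC#COC | intermediate
13 | 2-(but-3-yn-1-yl)-3-{[tri(propan-2-yl)silyl]oxy}buta-1,3-dien-1-one | O=C=C(CCC#C)C(=C)O[Si](C(C)C)(C(C)C)C(C)C | intermediate
14 | 4-(but-3-yn-1-yl)-3-methoxy-2-methyl-4-(1-{[tri(propan-2-yl)silyl]oxy}ethenyl)cyclobut-2-en-1-one (racemic at C4) | O=C1C(C)=C(OC)C1(CCC#C)C(=C)O[Si](C(C)C)(C(C)C)C(C)C | intermediate
15 | 4-(but-3-yn-1-yl)-3-methoxy-2-methyl-5-{[tri(propan-2-yl)silyl]oxy}hexa-1,3,5-trien-1-one | O=C=C(C)C(OC)=C(CCC#C)C(=C)O[Si](C(C)C)(C(C)C)C(C)C | intermediate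
16 | 4-(but-3-yn-1-yl)-3-methoxy-2-methyl-5-{[tri(propan-2-yl)silyl]oxy}cyclohexa-2,4-dien-1-one | O=C1CC(O[Si](C(C)C)(C(C)C)C(C)C)=C(CCC#C)C(OC)=C1C | intermediate
17 | 4-(but-3-yn-1-yl)-3-methoxy-2-methyl-5-{[tri(propan-2-yl)silyl]oxy}phenol | Oc1cc(O[Si](C(C)C)(C(C)C)C(C)C)c(CCC#C)c(OC)c1C | intermediate
18 | difluoroboron chelate of 19 (boron between the ketone oxygen and O4') | CCCC1=[O+][B-](F)(F)Oc2c1c(O[Si](C(C)C)(C(C)C)C(C)C)c(CCC#C)c(OC)c2C | intermediate
19 | 1-{3-(but-3-yn-1-yl)-6-hydroxy-4-methoxy-5-methyl-2-{[tri(propan-2-yl)silyl]oxy}phenyl}butan-1-one | CCCC(=O)c1c(O)c(C)c(OC)c(CCC#C)c1O[Si](C(C)C)(C(C)C)C(C)C | intermediate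
20 | methyl (2R)-2-(chlorocarbonyl)-2-methylpent-4-enoate | ClC(=O)[C@](C)(CC=C)C(=O)OC | intermediate
21 | methyl (2S)-7-{3-butanoyl-4-hydroxy-6-methoxy-5-methyl-2-{[tri(propan-2-yl)silyl]oxy}phenyl}-2-methyl-3-oxo-2-(prop-2-en-1-yl)hept-4-ynoate | COC(=O)[C@@](C)(CC=C)C(=O)C#CCCc1c(O[Si](C(C)C)(C(C)C)C(C)C)c(C(=O)CCC)c(O)c(C)c1OC | intermediate
22 | methyl (2S,4E)-7-{3-butanoyl-4-hydroxy-6-methoxy-5-methyl-2-{[tri(propan-2-yl)silyl]oxy}phenyl}-5-methoxy-2-methyl-3-oxo-2-(prop-2-en-1-yl)hept-4-enoate | COC(=O)[C@@](C)(CC=C)C(=O)/C=C(/OC)CCc1c(O[Si](C(C)C)(C(C)C)C(C)C)c(C(=O)CCC)c(O)c(C)c1OC | intermediate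
23 | (6S)-2-({3-butanoyl-4-hydroxy-6-methoxy-5-methyl-2-{[tri(propan-2-yl)silyl]oxy}phenyl}methyl)-5-hydroxy-3-methoxy-6-methyl-6-(prop-2-en-1-yl)cyclohexa-2,4-dien-1-one | O=C1C(Cc2c(O[Si](C(C)C)(C(C)C)C(C)C)c(C(=O)CCC)c(O)c(C)c2OC)=C(OC)C=C(O)[C@]1(C)CC=C | intermediate
24 | (4S)-2-({3-butanoyl-4-hydroxy-6-methoxy-5-methyl-2-{[tri(propan-2-yl)silyl]oxy}phenyl}methyl)-3,5-dihydroxy-4-methyl-4-(prop-2-en-1-yl)cyclohexa-2,5-dien-1-one | O=C1C=C(O)[C@](C)(CC=C)C(O)=C1Cc2c(O[Si](C(C)C)(C(C)C)C(C)C)c(C(=O)CCC)c(O)c(C)c2OC | intermediate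
25 | (4R)-2-butanoyl-6-({3-butanoyl-4-hydroxy-6-methoxy-5-methyl-2-{[tri(propan-2-yl)silyl]oxy}phenyl}methyl)-3,5-dihydroxy-4-methyl-4-(prop-2-en-1-yl)cyclohexa-2,5-dien-1-one | CCCC(=O)C1=C(O)[C@](C)(CC=C)C(O)=C(Cc2c(O[Si](C(C)C)(C(C)C)C(C)C)c(C(=O)CCC)c(O)c(C)c2OC)C1=O | intermediate
26 | (4R)-2-butanoyl-6-[(3-butanoyl-2,4-dihydroxy-6-methoxy-5-methylphenyl)methyl]-3,5-dihydroxy-4-methyl-4-(prop-2-en-1-yl)cyclohexa-2,5-dien-1-one | CCCC(=O)C1=C(O)[C@](C)(CC=C)C(O)=C(Cc2c(O)c(C(=O)CCC)c(O)c(C)c2OC)C1=O | intermediate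
27 | (4R)-2-butanoyl-6-[(3-butanoyl-2,4-dihydroxy-6-methoxy-5-methylphenyl)methyl]-3,5-dihydroxy-4-methyl-4-(3-methylbut-2-en-1-yl)cyclohexa-2,5-dien-1-one | CCCC(=O)C1=C(O)[C@](C)(CC=C(C)C)C(O)=C(Cc2c(O)c(C(=O)CCC)c(O)c(C)c2OC)C1=O | target

**Step count**

Total: 13 steps. Longest linear sequence: 10 steps (steps 3, 4, 6, 7, 8, 9, 10, 11, 12, 13 from hexa-1,5-diyne). The half ester 4 (steps 1 and 2) and the ynol ether 12 (step 5) come from side branches.

**Steps most likely to fail**

Step 6. The silyloxy group stabilises the cyclobutenone, so ring opening may need a temperature at which the ynol ether polymerises, the silyl enol ether is lost, or the phenol product adds to the vinylketene. The fallback uses known chemistry and gives up the benzannulation: ring B is taken as a preformed phenol and joined by a methylene coupling.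
- Setting out from 4 through its chloride 20, C-acylation of heptane-2,4-dione (MgCl2, pyridine, CH2Cl2) would give the triacylmethane methyl (2S)-4-acetyl-2-methyl-3,5-dioxo-2-(prop-2-en-1-yl)octanoate F1.
- Claisen ring closure of its dianion (LiN(i-Pr)2, THF) through the acetyl methyl group would give (4R)-2-butanoyl-3,5-dihydroxy-4-methyl-4-(prop-2-en-1-yl)cyclohexa-2,5-dien-1-one F2.
- Condensation of F2 with the known phenol aspidinol, 1-(2,6-dihydroxy-4-methoxy-3-methylphenyl)butan-1-one F3, and aqueous formaldehyde in dilute KOH, followed by separation from the two symmetrical dimers, comes back to the route at 26, which goes on to step 13.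

Step 10. The dienolate may fail to reach the hindered ester (unfavourable enolate geometry, competing enolisation of the aryl ketone), or the silyl ether may be lost under the basic conditions. The fallback changes the nucleophile from the enol ether dienolate to a 1,3-diketone dianion.
- Setting out from 22, 1 M HCl in THF at rt would hydrolyse only the enol ether to the diketone methyl (2S)-7-{3-butanoyl-4-hydroxy-6-methoxy-5-methyl-2-{[tri(propan-2-yl)silyl]oxy}phenyl}-2-methyl-3,5-dioxo-2-(prop-2-en-1-yl)heptanoate F4.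
- Excess LiN(i-Pr)2 in THF (−78 °C → rt) would then close ring A by the classical acylation of a β-diketone dianion with an ester and come back to the route at 24.

Step 2. The enzyme may discriminate the two ester groups incompletely, so that 4 is not enantiopure. The fallback is a resolution through a covalent auxiliary.
- Setting out from 3, KOH (1 equiv) in methanol would give the racemic half ester 2-(methoxycarbonyl)-2-methylpent-4-enoic acid F5.
- Oxalyl chloride would give its chloride, methyl 2-(chlorocarbonyl)-2-methylpent-4-enoate F6.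
- The lithium salt of (4S)-4-benzyl-1,3-oxazolidin-2-one would give two diastereomeric imides: methyl (2S)-2-{[(4S)-4-benzyl-2-oxo-1,3-oxazolidin-3-yl]carbonyl}-2-methylpent-4-enoate F7 and its (2R) epimer, methyl (2R)-2-{[(4S)-4-benzyl-2-oxo-1,3-oxazolidin-3-yl]carbonyl}-2-methylpent-4-enoate F8. They would be separated by chromatography or crystallisation.
- LiOH/H2O2 would cleave the imide of F7 and come back to the route at 4.

**Further compounds**

F1 | step 6 | methyl (2S)-4-acetyl-2-methyl-3,5-dioxo-2-(prop-2-en-1-yl)octanoate | COC(=O)[C@@](C)(CC=C)C(=O)C(C(C)=O)C(=O)CCC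
F2 | step 6 | (4R)-2-butanoyl-3,5-dihydroxy-4-methyl-4-(prop-2-en-1-yl)cyclohexa-2,5-dien-1-one | CCCC(=O)C1=C(O)[C@](C)(CC=C)C(O)=CC1=O
F3 | step 6 | 1-(2,6-dihydroxy-4-methoxy-3-methylphenyl)butan-1-one (aspidinol) | CCCC(=O)c1c(O)cc(OC)c(C)c1O
F4 | step 10 | methyl (2S)-7-{3-butanoyl-4-hydroxy-6-methoxy-5-methyl-2-{[tri(propan-2-yl)silyl]oxy}phenyl}-2-methyl-3,5-dioxo-2-(prop-2-en-1-yl)heptanoate | COC(=O)[C@@](C)(CC=C)C(=O)CC(=O)CCc1c(O[Si](C(C)C)(C(C)C)C(C)C)c(C(=O)CCC)c(O)c(C)c1OC
F5 | step 2 | 2-(methoxycarbonyl)-2-methylpent-4-enoic acid (racemic) | COC(=O)C(C)(CC=C)C(O)=O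
F6 | step 2 | methyl 2-(chlorocarbonyl)-2-methylpent-4-enoate (racemic) | COC(=O)C(C)(CC=C)C(Cl)=O
F7 | step 2 | methyl (2S)-2-{[(4S)-4-benzyl-2-oxo-1,3-oxazolidin-3-yl]carbonyl}-2-methylpent-4-enoate | COC(=O)[C@@](C)(CC=C)C(=O)N1[C@@H](Cc2ccccc2)COC1=O
F8 | step 2 | methyl (2R)-2-{[(4S)-4-benzyl-2-oxo-1,3-oxazolidin-3-yl]carbonyl}-2-methylpent-4-enoate | COC(=O)[C@](C)(CC=C)C(=O)N1[C@@H](Cc2ccccc2)COC1=O
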